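The route rests on disconnecting C9–C10. Ring A of the target (C1–C5, C10) carries oxygen at C3 para to the methylated quaternary C10 and the carboxyl-level C19 on C4, so it is a dearomatized 5-methylsalicylate. An iridium-catalysed intramolecular allylic alkylation lets the phenoxide para carbon C10 attack C9 of a dienyl carbonate. One operation closes ring B, sets C9 and C10, and leaves the C7=C8 alkene, the C9 vinyl group and a ring A dienone for the later C4/C5, C2/C3 and side-chain work. The precursor is methyl 2-hydroxy-5-methylbenzoate carrying at position 6 a (2Z,4E)-3-methylhexa-2,4-dienyl chain that ends in a methyl carbonate.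

Key step: step 9

Convention: labdane numbering is used for all bicyclic compounds (ring A: C1–C5, C10; ring B: C5–C10; C19 is the carboxyl-level carbon on C4); α is the face of the C10 methyl group, β the face of H-5 and H-9.

Assumption: the ligand antipodes named in steps 9 and 17 follow the usual facial models for these catalysts; if a test run shows the opposite sense, the mirror-image ligand is used and nothing else changes.

Step 1
Reactants: 1 3-bromo-4-methylphenol
Product: 2 2-bromo-4-(methoxymethoxy)-1-methylbenzene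
Conditions: MOMCl, i-Pr2NEt, CH2Cl2, 0 °C → rt
Reagents that add atoms: chloromethyl methyl ether, COCCl
Why: Williamson-type O-alkylation of the phenol gives the MOM ether, which later acidifies and directs the neighbouring ring position.

Step 2
Reactants: 2 2-bromo-4-(methoxymethoxy)-1-methylbenzene; 3 methyl chloroformate
Product: 5 methyl 6-bromo-2-(methoxymethoxy)-5-methylbenzoate, via aryllithium 4 (not isolated)
Conditions: LiN(i-Pr)2, THF, −78 °C; then inverse addition to ClCO2Me, −78 °C → rt
Reagents that add atoms: none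
Why: Directed ortho-metalation, in which the amide base removes the proton flanked by the MOM ether and bromine (the most acidic site, with no bromine–lithium exchange at −78 °C), followed by acylation of the aryllithium.

Step 3
Reactants: 6 but-2-yn-1-ol
Product: 8 (2Z)-3-iodobut-2-en-1-ol, via cyclic alkenylalanate 7 (not isolated)
Conditions: NaAlH2(OCH2CH2OMe)2, THF, 0 °C → rt; then I2, −78 → 0 °C
Reagents that add atoms: iodine, II
Why: Hydroxyl-directed trans-hydroalumination of the propargylic alcohol and iodinolysis with retention place iodine on C3 cis to the carbinol carbon, which fixes the Z geometry of the later ring B alkene.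

Step 4
Reactants: 8 (2Z)-3-iodobut-2-en-1-ol
Product: 9 (2Z)-1-bromo-3-iodobut-2-ene
Conditions: PBr3, Et2O, 0 °C
Reagents that add atoms: phosphorus tribromide, BrP(Br)Br
Why: SN2 bromination of a primary allylic alcohol through its phosphite ester at low temperature leaves the alkenyl iodide and the alkene geometry untouched.

Step 5
Reactants: 5 methyl 6-bromo-2-(methoxymethoxy)-5-methylbenzoate; 9 (2Z)-1-bromo-3-iodobut-2-ene
Product: 11 methyl 6-[(2Z)-3-iodobut-2-en-1-yl]-2-(methoxymethoxy)-5-methylbenzoate, via arylmagnesium chloride 10 (not isolated)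
Conditions: i-PrMgCl·LiCl, THF, −15 °C; then Li2CuCl4 (5 mol%), 9, −30 → 0 °C
Reagents that add atoms: none
Why: Bromine–magnesium exchange, helped by the ortho ester and tolerant of it at low temperature, followed by copper-catalysed SN2 coupling at the primary allylic bromide; the γ carbon is fully substituted, so direct substitution with retention of the Z alkene is expected.

Step 6
Reactants: 11 methyl 6-[(2Z)-3-iodobut-2-en-1-yl]-2-(methoxymethoxy)-5-methylbenzoate; 12 (2E)-3-(tributylstannyl)prop-2-en-1-ol
Product: 13 methyl 6-[(2Z,4E)-6-hydroxy-3-methylhexa-2,4-dien-1-yl]-2-(methoxymethoxy)-5-methylbenzoate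
Conditions: Pd(PPh3)4 (5 mol%), CuI (10 mol%), DMF, 40 °C
Reagents that add atoms: none
Why: Stille coupling of the alkenyl iodide with the (E)-alkenylstannane under zerovalent palladium proceeds with retention at both alkenes and tolerates the free alcohol.

Step 7
Reactants: 13 methyl 6-[(2Z,4E)-6-hydroxy-3-methylhexa-2,4-dien-1-yl]-2-(methoxymethoxy)-5-methylbenzoate; 3 methyl chloroformate
Product: 14 methyl 6-{(2Z,4E)-6-[(methoxycarbonyl)oxy]-3-methylhexa-2,4-dien-1-yl}-2-(methoxymethoxy)-5-methylbenzoate
Conditions: ClCO2Me, pyridine, CH2Cl2, 0 °C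
Reagents that add atoms: none
Why: Acylation of the primary allylic alcohol by the chloroformate with pyridine as base gives the carbonate.

Step 8
Reactants: 14 methyl 6-{(2Z,4E)-6-[(methoxycarbonyl)oxy]-3-methylhexa-2,4-dien-1-yl}-2-(methoxymethoxy)-5-methylbenzoate
Product: 15 methyl 2-hydroxy-6-{(2Z,4E)-6-[(methoxycarbonyl)oxy]-3-methylhexa-2,4-dien-1-yl}-5-methylbenzoate
Conditions: HCl (0.3 M) in MeOH/THF, 0 °C → rt
Reagents that add atoms: none
Why: Acid-catalysed acetal methanolysis removes the aryl MOM group, which is activated by the ortho ester, under conditions too mild to ionise the primary allylic carbonate or to move the skipped alkenes.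

Step 9
Reactants: 15 methyl 2-hydroxy-6-{(2Z,4E)-6-[(methoxycarbonyl)oxy]-3-methylhexa-2,4-dien-1-yl}-5-methylbenzoate
Product: 16 methyl (4aS,5R)-5-ethenyl-4a,6-dimethyl-2-oxo-2,4a,5,8-tetrahydronaphthalene-1-carboxylate
Conditions: [Ir(cod)Cl]2 (2.5 mol%), (Ra,R,R)-L (5 mol%; L = O,O′-(1,1′-binaphthalene-2,2′-diyl) N,N-bis(1-phenylethyl)phosphoramidite), n-PrNH2 pre-activation, Li2CO3 (0.5 equiv), THF, 50 °C
Reagents that add atoms: none
Why: Proposed new method: the iridium phosphoramidite catalyst ionises the methyl carbonate to an allyl complex of trivalent iridium spanning C9–C11–C12, and the phenoxide of 15 attacks the substituted terminus C9 through its para carbon C10, anti to the metal, after which loss of CO2 and methanol makes the dearomatization irreversible. The closest known reaction types are the iridium-catalysed enantioselective intramolecular allylic dearomatization of para-tethered phenols to spirocyclohexadienones and the para-selective iridium-catalysed allylic cyclization of meta-tethered phenols; new here is a meta tether that ends on a substituted para carbon, so that a fused ring with a quaternary centre forms. Ring B closes in a 6-exo mode (C10, C5, C6, C7, C8 and C9 in the ring, C11=C12 left outside as the vinyl group), and the (2Z) alkene holds C6 and C9 cis so that C9 can reach C10. C9 is set by the ligand, which fixes the allyl face bound to iridium, and C10 by the arene face that is presented when the C11–C12 terminus with its metal fragment points away from ring A and lies between C1–H and the C10 methyl group, which puts vinyl and methyl cis. The step needs attack at C9 rather than C12 (iridium favours the substituted terminus, and a six-membered ring competes with an eight-membered one) and at C10 rather than at oxygen or the ester-bearing ortho carbon C4 (oxygen cannot reach the allyl unit, and C4 is flanked by substituents on both sides and would lose the conjugation of the hydrogen-bonded salicylate, whereas C10 has a free C1–H neighbour). Li2CO3 as the only base keeps the medium near neutral, so the acidic C6 protons of the dienone should stay in place.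

Step 10
Reactants: 16 methyl (4aS,5R)-5-ethenyl-4a,6-dimethyl-2-oxo-2,4a,5,8-tetrahydronaphthalene-1-carboxylate
Product: 18 methyl (4aS,5R)-5-ethenyl-4a,6-dimethyl-2-oxo-2,3,4,4a,5,8-hexahydronaphthalene-1-carboxylate, via potassium dienolate 17 (not isolated)
Conditions: K[(s-Bu)3BH] (1.05 equiv), THF, −78 °C; AcOH quench
Reagents that add atoms: none
Why: Conjugate hydride reduction with a bulky trialkylborohydride adds hydride to C1, the unhindered β-CH of the dienone, rather than to the fully substituted C5 or the cross-conjugated carbonyl, and protonation of the enolate gives the 4-en-3-one ester.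

Step 11
Reactants: 18 methyl (4aS,5R)-5-ethenyl-4a,6-dimethyl-2-oxo-2,3,4,4a,5,8-hexahydronaphthalene-1-carboxylate
Product: 20 methyl (1S,4aR,5R,8aS)-5-ethenyl-1,4a,6-trimethyl-2-oxo-1,2,3,4,4a,5,8,8a-octahydronaphthalene-1-carboxylate, via lithium enolate 19 (not isolated)
Conditions: Li (2.2 equiv), t-BuOH (1 equiv), NH3/THF, −78 °C; isoprene; then MeI, −78 °C → rt
Reagents that add atoms: iodomethane, CI
Why: Dissolving-metal reductive alkylation (Stork type) reduces the alkylidene β-keto ester, protonates C5 on the β face to give the trans ring fusion, and methylates the β-keto ester enolate at C4 from the β face, away from the syn-axial C10 methyl group, so that the ester ends axial and cis to that methyl group.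

Step 12
Reactants: 20 methyl (1S,4aR,5R,8aS)-5-ethenyl-1,4a,6-trimethyl-2-oxo-1,2,3,4,4a,5,8,8a-octahydronaphthalene-1-carboxylate
Product: 22 2β-hydroxy derivative of keto ester 20 (equatorial C2–OH cis to H-5), via potassium enolate 21 (not isolated)
Conditions: KN(SiMe3)2, THF, −78 °C; 2-(phenylsulfonyl)-3-phenyloxaziridine, −78 °C; AcOH quench
Reagents that add atoms: 2-(phenylsulfonyl)-3-phenyloxaziridine, O=S(=O)(N1OC1c1ccccc1)c1ccccc1
Why: Enolate α-hydroxylation with a sulfonyloxaziridine (Davis oxidation) can occur only at C2 because C4 is quaternary, and the oxidant adds from the β face, anti to the syn-axial C10 methyl group and C4 ester, giving the equatorial 2β-alcohol without touching the alkenes.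

Step 13
Reactants: 22 2β-hydroxy derivative of keto ester 20
Product: 24 2β,3β,19-triol (ester reduced to CH2OH; 3-OH axial), via diol ester 23 (not isolated)
Conditions: Li[(s-Bu)3BH] (2.5 equiv), THF, −78 °C; then LiAlH4 (4 equiv), −78 °C → rt; NaOH/H2O2 work-up
Reagents that add atoms: none
Why: Two hydride reductions in sequence, in which the bulky trialkylborohydride attacks the C3 ketone along the equatorial trajectory (α face), as with 4,4-disubstituted 3-oxo terpenoids and 2-oxygenated cyclohexanones, to give the axial 3β-alcohol cis to the 2β-hydroxyl, and LiAlH4 then reduces the hindered axial ester to the C19 carbinol.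

Step 14
Reactants: 24 2β,3β,19-triol
Product: 25 2,3-O-isopropylidene acetal of triol 24 (C19–OH free)
Conditions: 2,2-dimethoxypropane, PPTS (cat.), acetone, rt
Reagents that add atoms: 2,2-dimethoxypropane, COC(C)(C)OC
Why: Acid-catalysed transketalization selects the cis-2,3-diol, whose oxygens are gauche, whereas the C3 and C19 oxygens are anti and cannot be bridged.

Step 15
Reactants: 26 methyl acetoacetate
Product: 27 methyl (2E)-3-{[(trifluoromethyl)sulfonyl]oxy}but-2-enoate
Conditions: Tf2O, aq. Me4NOH, toluene, 5 °C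
Reagents that add atoms: trifluoromethanesulfonic anhydride, O=S(=O)(OS(=O)(=O)C(F)(F)F)C(F)(F)F
Why: O-sulfonylation of the β-keto ester enolate, which with a non-coordinating ammonium counter-ion in a two-phase medium reacts in its extended form and gives the (E)-enol triflate.

Step 16
Reactants: 25 2,3-O-isopropylidene acetal of triol 24; 27 methyl (2E)-3-{[(trifluoromethyl)sulfonyl]oxy}but-2-enoate
Product: 29 methyl (E)-enoate with side chain C9–CH2CH2–C(CH3)=CH–CO2Me, via alkylborane 28 (not isolated)
Conditions: 9-BBN (2.5 equiv), THF, rt; then 27, PdCl2(dppf) (5 mol%), K3PO4 (aq.), DMF, rt → 50 °C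
Reagents that add atoms: none
Why: Hydroboration with 9-BBN selects the monosubstituted vinyl group over the trisubstituted C7=C8 alkene and places boron on C12, and B-alkyl Suzuki–Miyaura coupling with the enol triflate then forms C12–C13 with retention of the E geometry (the C19 hydroxyl is borylated in passing and set free again in the aqueous medium).

Step 17
Reactants: 29 methyl (E)-enoate
Product: 30 saturated methyl ester with (13R)-methyl (side chain C9–CH2CH2–CH(CH3)–CH2–CO2Me)
Conditions: Cu(OAc)2 (5 mol%), (S)-DTBM-SEGPHOS (5.5 mol%), (EtO)2MeSiH (3 equiv), t-BuOH (3 equiv), toluene, 0 °C → rt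
Reagents that add atoms: none
Why: Copper hydride catalysed asymmetric conjugate reduction of the β,β-disubstituted enoate, in which the chiral bisphosphine copper hydride adds hydride to one face of C13 and sets 13R under catalyst control while isolated alkenes are left alone.

Step 18
Reactants: 30 saturated methyl ester with (13R)-methyl
Product: 31 hydroxy acid (C15 carboxylic acid; C19–OH; acetonide)
Conditions: LiOH, THF/MeOH/H2O, rt; then HCl (1 M) to pH 3
Reagents that add atoms: LiOH (lithium hydroxide), [Li+].[OH-]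
Why: Saponification of the unhindered methyl ester, to which the acetonide and the C19 carbinol are inert.

Step 19
Reactants: 31 hydroxy acid
Product: 32 aldehyde acid (C19 aldehyde; acetonide)
Conditions: Dess–Martin periodinane, NaHCO3, CH2Cl2, 0 °C → rt
Reagents that add atoms: none
Why: Dess–Martin oxidation of the neopentyl primary alcohol to the aldehyde under buffered conditions; C4 carries no hydrogen, so the aldehyde cannot epimerize.

Step 20
Reactants: 32 aldehyde acid
Product: 33 2β,3β-dihydroxy aldehyde acid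
Conditions: HCl (1 M aq.), THF, rt
Reagents that add atoms: none
Why: Mild aqueous acid hydrolyses the acetonide (ketal hydrolysis) and frees the cis-diol without affecting the aldehyde or the trisubstituted alkene.

Step 21
Reactants: 33 2β,3β-dihydroxy aldehyde acid
Product: 34 (3R)-5-[(1R,4aS,5S,6R,7S,8aS)-7-acetoxy-5-formyl-6-hydroxy-2,5,8a-trimethyl-1,4,4a,5,6,7,8,8a-octahydronaphthalen-1-yl]-3-methylpentanoic acid
Conditions: Ac2O (3 equiv), pyridine, CH2Cl2, 0 °C; aq. NaHCO3, then acidify
Reagents that add atoms: acetic anhydride, CC(=O)OC(C)=O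
Why: Selective O-acetylation of the equatorial C2 hydroxyl, since the axial C3 hydroxyl next to the quaternary C4 is too hindered to react without a nucleophilic catalyst, and the mixed anhydride at C15 is hydrolysed on aqueous work-up.

Compound list
1 | 3-bromo-4-methylphenol | Cc1ccc(O)cc1Br | starting material
2 | 2-bromo-4-(methoxymethoxy)-1-methylbenzene | COCOc1ccc(C)c(Br)c1 | intermediate
3 | methyl chloroformate | COC(Cl)=O | starting material
4 | [2-bromo-6-(methoxymethoxy)-3-methylphenyl]lithium | COCOc1ccc(C)c(Br)c1[Li] | intermediate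
5 | methyl 6-bromo-2-(methoxymethoxy)-5-methylbenzoate | COCOc1ccc(C)c(Br)c1C(=O)OC | intermediate
6 | but-2-yn-1-ol | CC#CCO | starting material
7 | cyclic sodium alkenylalanate (Al bonded to C3 and to the oxygen of the butenol) | [Na+].CC1=CCO[Al-]1(OCCOC)OCCOC | intermediate
8 | (2Z)-3-iodobut-2-en-1-ol | C/C(I)=C/CO | intermediate
9 | (2Z)-1-bromo-3-iodobut-2-ene | C/C(I)=C/CBr | intermediate
10 | [2-(methoxycarbonyl)-3-(methoxymethoxy)-6-methylphenyl]magnesium chloride | COCOc1ccc(C)c([Mg]Cl)c1C(=O)OC | intermediate
11 | methyl 6-[(2Z)-3-iodobut-2-en-1-yl]-2-(methoxymethoxy)-5-methylbenzoate | COCOc1ccc(C)c(C/C=C(C)\I)c1C(=O)OC | intermediate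
12 | (2E)-3-(tributylstannyl)prop-2-en-1-ol | CCCC[Sn](CCCC)(CCCC)/C=C/CO | starting material
13 | methyl 6-[(2Z,4E)-6-hydroxy-3-methylhexa-2,4-dien-1-yl]-2-(methoxymethoxy)-5-methylbenzoate | COCOc1ccc(C)c(C/C=C(C)\C=C\CO)c1C(=O)OC | intermediate
14 | methyl 6-{(2Z,4E)-6-[(methoxycarbonyl)oxy]-3-methylhexa-2,4-dien-1-yl}-2-(methoxymethoxy)-5-methylbenzoate | COCOc1ccc(C)c(C/C=C(C)\C=C\COC(=O)OC)c1C(=O)OC | intermediate
15 | methyl 2-hydroxy-6-{(2Z,4E)-6-[(methoxycarbonyl)oxy]-3-methylhexa-2,4-dien-1-yl}-5-methylbenzoate (key-step precursor) | COC(=O)c1c(O)ccc(C)c1C/C=C(C)\C=C\COC(=O)OC | intermediate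
16 | methyl (4aS,5R)-5-ethenyl-4a,6-dimethyl-2-oxo-2,4a,5,8-tetrahydronaphthalene-1-carboxylate (ring A 1,4-dien-3-one; 9α-vinyl, 10α-methyl, C7=C8) | O=C1C=C[C@@]2(C)[C@H](C=C)C(C)=CCC2=C1C(=O)OC | intermediate
17 | potassium dienolate of 18 (O–C3=C2, after hydride addition to C1) | [K]OC1=CC[C@@]2(C)[C@H](C=C)C(C)=CCC2=C1C(=O)OC | intermediate
18 | methyl (4aS,5R)-5-ethenyl-4a,6-dimethyl-2-oxo-2,3,4,4a,5,8-hexahydronaphthalene-1-carboxylate | O=C1CC[C@@]2(C)[C@H](C=C)C(C)=CCC2=C1C(=O)OC | intermediate
19 | lithium enolate (O–C3=C4 ester enolate, 5β-H) | [Li]OC=1CC[C@@]2(C)[C@H](C=C)C(C)=CC[C@@H]2C=1C(=O)OC | intermediate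
20 | methyl (1S,4aR,5R,8aS)-5-ethenyl-1,4a,6-trimethyl-2-oxo-1,2,3,4,4a,5,8,8a-octahydronaphthalene-1-carboxylate (3-ketone; 4β-methyl, 4α-CO2Me; 5β-H) | O=C1CC[C@@]2(C)[C@H](C=C)C(C)=CC[C@@H]2[C@]1(C)C(=O)OC | intermediate
21 | potassium C2=C3 enolate of 20 | [K]OC1=CC[C@@]2(C)[C@H](C=C)C(C)=CC[C@@H]2[C@]1(C)C(=O)OC | intermediate
22 | 2β-hydroxy derivative of 20 (equatorial OH at C2) | O=C1[C@@H](O)C[C@@]2(C)[C@H](C=C)C(C)=CC[C@@H]2[C@]1(C)C(=O)OC | intermediate
23 | 2β,3β-diol methyl ester (3-OH axial; present in the flask as its lithium alkoxide) | O[C@H]1C[C@@]2(C)[C@H](C=C)C(C)=CC[C@@H]2[C@](C)(C(=O)OC)[C@H]1O | intermediate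
24 | 2β,3β,19-triol | O[C@H]1C[C@@]2(C)[C@H](C=C)C(C)=CC[C@@H]2[C@](C)(CO)[C@H]1O | intermediate
25 | 2,3-O-isopropylidene acetal of 24 | CC1(C)O[C@H]2C[C@@]3(C)[C@H](C=C)C(C)=CC[C@@H]3[C@](C)(CO)[C@H]2O1 | intermediate
26 | methyl acetoacetate | CC(=O)CC(=O)OC | starting material
27 | methyl (2E)-3-{[(trifluoromethyl)sulfonyl]oxy}but-2-enoate | C/C(OS(=O)(=O)C(F)(F)F)=C\C(=O)OC | intermediate
28 | B-alkyl-9-BBN adduct of 25 (boron on C12; C19–O also borylated) | CC1(C)O[C@H]2C[C@@]3(C)[C@H](CCB4C5CCCC4CCC5)C(C)=CC[C@@H]3[C@](C)(COB4C5CCCC4CCC5)[C@H]2O1 | intermediate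
29 | methyl (E)-enoate (side chain C9–CH2CH2–C(CH3)=CH–CO2Me; acetonide; C19–OH) | CC1(C)O[C@H]2C[C@@]3(C)[C@H](CC/C(C)=C/C(=O)OC)C(C)=CC[C@@H]3[C@](C)(CO)[C@H]2O1 | intermediate
30 | saturated methyl ester, 13R (acetonide; C19–OH) | CC1(C)O[C@H]2C[C@@]3(C)[C@H](CC[C@@H](C)CC(=O)OC)C(C)=CC[C@@H]3[C@](C)(CO)[C@H]2O1 | intermediate
31 | hydroxy acid (C15 acid; C19–OH; acetonide) | CC1(C)O[C@H]2C[C@@]3(C)[C@H](CC[C@@H](C)CC(=O)O)C(C)=CC[C@@H]3[C@](C)(CO)[C@H]2O1 | intermediate
32 | aldehyde acid (C19 aldehyde; acetonide) | CC1(C)O[C@H]2C[C@@]3(C)[C@H](CC[C@@H](C)CC(=O)O)C(C)=CC[C@@H]3[C@](C)(C=O)[C@H]2O1 | intermediate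
33 | 2β,3β-dihydroxy aldehyde acid | O[C@H]1C[C@@]2(C)[C@H](CC[C@@H](C)CC(=O)O)C(C)=CC[C@@H]2[C@](C)(C=O)[C@H]1O | intermediate
34 | (3R)-5-[(1R,4aS,5S,6R,7S,8aS)-7-acetoxy-5-formyl-6-hydroxy-2,5,8a-trimethyl-1,4,4a,5,6,7,8,8a-octahydronaphthalen-1-yl]-3-methylpentanoic acid | CC(=O)O[C@H]1C[C@@]2(C)[C@H](CC[C@@H](C)CC(=O)O)C(C)=CC[C@@H]2[C@](C)(C=O)[C@H]1O | target

Total step count: 21. Longest linear sequence: 18 steps (steps 1, 2, 5–14 and 16–21, from 3-bromo-4-methylphenol).

Steps most likely to fail

Step 9. Bond formation may go through the ester-bearing ortho carbon instead of the para carbon, the two arene faces may be poorly distinguished (loss of the C9/C10 relationship), or the branched alkenyl substituent on the allyl terminus may erode enantiocontrol. The fallback sets out from 11 and returns at 16, and takes C9 from a reagent-controlled epoxidation and an SN2 inversion instead of from the allyl face. Acid methanolysis of the MOM group (HCl, MeOH) gives methyl 2-hydroxy-6-[(2Z)-3-iodobut-2-en-1-yl]-5-methylbenzoate F1. Stille coupling with 12 gives methyl 2-hydroxy-6-[(2Z,4E)-6-hydroxy-3-methylhexa-2,4-dien-1-yl]-5-methylbenzoate F2. Sharpless asymmetric epoxidation of the allylic alcohol (Ti(Oi-Pr)4 and D-(−)-diethyl tartrate in stoichiometric amount because the salicylate binds titanium, t-BuOOH, −20 °C) gives methyl 2-hydroxy-6-{(2Z)-3-[(2R,3R)-3-(hydroxymethyl)oxiran-2-yl]but-2-en-1-yl}-5-methylbenzoate F3, in which C9 is an allylic epoxide carbon of defined configuration. Cs2CO3 in t-BuOH then lets the phenoxide para carbon open the epoxide at C9 with inversion (alkylative dearomatization of a phenoxide, 6-exo) to methyl (4aS,5R)-5-[(1S)-1,2-dihydroxyethyl]-4a,6-dimethyl-2-oxo-2,4a,5,8-tetrahydronaphthalene-1-carboxylate F4. Corey–Winter olefination through the cyclic thionocarbonate F5 (1,1′-thiocarbonyldiimidazole; then P(OMe)3) turns the C11/C12 diol into the vinyl group of 16; tying up the diol also drains any reversible conjugate addition of the new hydroxyls to the dienone.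

Step 5. The halogen–magnesium exchange may be slow or the aryl Grignard may attack an ester group, and the allylic substitution may proceed with transposition or with loss of the Z geometry. The fallback sets out from 5 and returns at 11, and avoids both the aryl-magnesium species and the allylic substitution. Stille coupling of 5 with allyltributylstannane (Pd(PPh3)4, toluene, 100 °C) gives methyl 6-allyl-2-(methoxymethoxy)-5-methylbenzoate F6. Oxidative cleavage (OsO4 cat., NaIO4, 2,6-lutidine) gives methyl 2-(methoxymethoxy)-5-methyl-6-(2-oxoethyl)benzoate F7, which is used at once. A Z-selective Wittig iodo-olefination (Stork–Zhao type) with the ylide Ph3P=C(I)CH3, made from ethyltriphenylphosphonium iodide, n-BuLi, I2 and NaN(SiMe3)2 at −78 °C, gives 11.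

Step 17. Facial control at C13 rests on the catalyst alone, with no help from the remote ring stereocentres, so incomplete or reversed selectivity would give C13 epimers that are hard to separate. The fallback sets out from 25 and returns at 31, and takes C13 from the chiral pool. Silylation of the C19 hydroxyl (t-BuMe2SiCl, imidazole) gives the silyl ether F8. Hydroboration of the vinyl group with 9-BBN and oxidation (NaOH, H2O2) gives the C12 primary alcohol F9, and CBr4/PPh3 gives the C12 bromide F10. Magnesium insertion gives the Grignard reagent F11, which opens (R)-β-butyrolactone (C[C@@H]1CC(=O)O1) at the methyl-bearing carbon with inversion under CuBr·SMe2 catalysis to give the (13R)-acid F12. Bu4NF removes the silyl group and gives 31.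

Further compounds
F1 | step 9 | methyl 2-hydroxy-6-[(2Z)-3-iodobut-2-en-1-yl]-5-methylbenzoate | COC(=O)c1c(O)ccc(C)c1C/C=C(C)\I
F2 | step 9 | methyl 2-hydroxy-6-[(2Z,4E)-6-hydroxy-3-methylhexa-2,4-dien-1-yl]-5-methylbenzoate | COC(=O)c1c(O)ccc(C)c1C/C=C(C)\C=C\CO
F3 | step 9 | methyl 2-hydroxy-6-{(2Z)-3-[(2R,3R)-3-(hydroxymethyl)oxiran-2-yl]but-2-en-1-yl}-5-methylbenzoate | COC(=O)c1c(O)ccc(C)c1C/C=C(C)\[C@H]1O[C@@H]1CO
F4 | step 9 | methyl (4aS,5R)-5-[(1S)-1,2-dihydroxyethyl]-4a,6-dimethyl-2-oxo-2,4a,5,8-tetrahydronaphthalene-1-carboxylate | O=C1C=C[C@@]2(C)[C@H]([C@H](O)CO)C(C)=CCC2=C1C(=O)OC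
F5 | step 9 | cyclic thionocarbonate of F4 (2-thioxo-1,3-dioxolan-4-yl group on C9) | O=C1C=C[C@@]2(C)[C@H]([C@H]3COC(=S)O3)C(C)=CCC2=C1C(=O)OC
F6 | step 5 | methyl 6-allyl-2-(methoxymethoxy)-5-methylbenzoate | COCOc1ccc(C)c(CC=C)c1C(=O)OC
F7 | step 5 | methyl 2-(methoxymethoxy)-5-methyl-6-(2-oxoethyl)benzoate | COCOc1ccc(C)c(CC=O)c1C(=O)OC
F8 | step 17 | C19 tert-butyldimethylsilyl ether of 25 | CC1(C)O[C@H]2C[C@@]3(C)[C@H](C=C)C(C)=CC[C@@H]3[C@](C)(CO[Si](C)(C)C(C)(C)C)[C@H]2O1
F9 | step 17 | C12 primary alcohol (C9–CH2CH2OH) from F8 | CC1(C)O[C@H]2C[C@@]3(C)[C@H](CCO)C(C)=CC[C@@H]3[C@](C)(CO[Si](C)(C)C(C)(C)C)[C@H]2O1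
F10 | step 17 | C12 bromide (C9–CH2CH2Br) | CC1(C)O[C@H]2C[C@@]3(C)[C@H](CCBr)C(C)=CC[C@@H]3[C@](C)(CO[Si](C)(C)C(C)(C)C)[C@H]2O1
F11 | step 17 | C12 alkylmagnesium bromide | CC1(C)O[C@H]2C[C@@]3(C)[C@H](CC[Mg]Br)C(C)=CC[C@@H]3[C@](C)(CO[Si](C)(C)C(C)(C)C)[C@H]2O1
F12 | step 17 | (13R)-acid with C19 silyl ether (silylated 31) | CC1(C)O[C@H]2C[C@@]3(C)[C@H](CC[C@@H](C)CC(=O)O)C(C)=CC[C@@H]3[C@](C)(CO[Si](C)(C)C(C)(C)C)[C@H]2O1
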